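**Plan**
Atom labels: ring C1 (the CH) to C14 with C3=C4, C7=C8, C11=C12; carbinol carbon C15. The retrosynthesis cuts C1–C15 first (boronate 1,2-shift joining a C17 macrocycle to a C13 chain), then ring bond C2–C3 (alkyl–alkenyl coupling) and C13–C14 (allyl–allyl coupling); both halves come from geranylacetone.
Enabling feature: C15 bears CH3, an unbranched CH2 and O, so it is a masked methyl carbinol whose C–H can be exchanged for a C–C bond by way of boron. C1 is a CH between two CH2 groups with C3=C4 one carbon away, so C1/C2 are a masked terminal alkene (diboration) and C2–C3 an sp3–sp2 coupling site.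
Forward: geranylacetone → alkyne → (E)-bromoalkene → allylic alcohol → bromide → allylated tetraene → enantioselective diboration → Suzuki closure of the 14-membered ring (the only ring) → neopentyl glycol boronate. Separately geranylacetone → (R)-alcohol → (S)-TIB ester; the two halves are joined in the last step.
Stereochemistry: C1 (R) comes from the catalyst-controlled diboration and is kept with retention in the coupling and in the 1,2-shift. C15 (S) comes from the enzymatic reduction, relayed by Mitsunobu inversion, retentive lithiation–borylation, invertive 1,2-shift and retentive C–B oxidation. The (E)-alkenes come from geranylacetone, syn-carboalumination and (E)-selective allylic oxidation.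

Key step: step 11

Assumption: geranylacetone is used as the isomerically pure (E)-isomer, and the TADDOL phosphonite enantiomer of step 8 (written as S,S) is taken to be the one that gives the (2S)-bis(boronate); otherwise its mirror image is used.

**Step 1**
Reactants: 1 (5E)-6,10-dimethylundeca-5,9-dien-2-one (geranylacetone)
Product: 2 (2R,5E)-6,10-dimethylundeca-5,9-dien-2-ol
Conditions: Lactobacillus kefir alcohol dehydrogenase (R-selective), NADP+ (cat.), MgCl2, iPrOH/phosphate buffer pH 7, 30 °C
Reagents that add atoms: none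
Why: Enzymatic ketone reduction with isopropanol as hydride donor, in which the anti-Prelog enzyme should deliver hydride to the Si face of the methyl/primary-alkyl ketone and so set the (R)-carbinol, the isolated alkenes being inert.

**Step 2**
Reactants: 2 (2R,5E)-6,10-dimethylundeca-5,9-dien-2-ol
Product: 3 (2S,5E)-6,10-dimethylundeca-5,9-dien-2-yl 2,4,6-tri(propan-2-yl)benzoate (TIB ester)
Conditions: 2,4,6-iPr3C6H2CO2H, PPh3, DIAD, THF, 0 °C → rt
Reagents that add atoms: 2,4,6-tri(propan-2-yl)benzoic acid, CC(C)c1cc(C(C)C)c(C(=O)O)c(C(C)C)c1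
Why: Mitsunobu esterification, in which SN2 displacement of the oxyphosphonium by the hindered carboxylate should invert C2 to the (S)-ester that carries both the directing group for α-lithiation and the leaving group for the later 1,2-shift.

**Step 3**
Reactants: 1 (5E)-6,10-dimethylundeca-5,9-dien-2-one
Product: 5 (5E)-6,10-dimethylundeca-5,9-dien-1-yne, via enol phosphate 4 (not isolated)
Conditions: LDA (1.05 equiv), THF, −78 °C; ClP(O)(OEt)2, −78 °C → rt; LDA (2.3 equiv), −78 °C → rt
Reagents that add atoms: none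
Why: Negishi conversion of a methyl ketone into a terminal alkyne by kinetic enolisation at the methyl group, O-phosphorylation and base-induced elimination of the enol phosphate, with the trisubstituted alkenes untouched.

**Step 4**
Reactants: 5 (5E)-6,10-dimethylundeca-5,9-dien-1-yne
Product: 7 (1E,5E)-1-bromo-2,6,10-trimethylundeca-1,5,9-triene, via alkenylalane 6 (not isolated)
Conditions: AlMe3 (2 equiv), Cp2ZrCl2 (0.25 equiv), CH2Cl2, 0 °C → rt; NBS, THF, −78 → 0 °C
Reagents that add atoms: trimethylaluminium, C[Al](C)C; N-bromosuccinimide, O=C1CCC(=O)N1Br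
Why: Zirconium-catalysed Negishi carboalumination, in which syn addition of CH3–Al across the terminal alkyne should fix the (E)-geometry and bromodealumination should go with retention.

**Step 5**
Reactants: 7 (1E,5E)-1-bromo-2,6,10-trimethylundeca-1,5,9-triene
Product: 8 (2E,6E,10E)-11-bromo-2,6,10-trimethylundeca-2,6,10-trien-1-ol
Conditions: SeO2 (0.5 equiv), tBuOOH (3 equiv), salicylic acid (0.1 equiv), CH2Cl2, 0 °C → rt; NaBH4, MeOH, 0 °C
Reagents that add atoms: tert-butyl hydroperoxide, CC(C)(C)OO
Why: Selenium dioxide allylic oxidation (ene reaction then [2,3]-sigmatropic shift), which should take place at the (E)-methyl group of the terminal, most electron-rich alkene as in farnesyl acetate, the bromoalkene being deactivated and the borohydride work-up returning any enal to the alcohol.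

**Step 6**
Reactants: 8 (2E,6E,10E)-11-bromo-2,6,10-trimethylundeca-2,6,10-trien-1-ol
Product: 9 (1E,5E,9E)-1,11-dibromo-2,6,10-trimethylundeca-1,5,9-triene
Conditions: CBr4, PPh3, CH2Cl2, 0 °C
Reagents that add atoms: tetrabromomethane, BrC(Br)(Br)Br
Why: Appel bromination, an SN2 displacement at the primary allylic carbon that should proceed without allylic transposition at low temperature.

**Step 7**
Reactants: 9 (1E,5E,9E)-1,11-dibromo-2,6,10-trimethylundeca-1,5,9-triene
Product: 10 (1E,5E,9E)-1-bromo-2,6,10-trimethyltetradeca-1,5,9,13-tetraene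
Conditions: allylmagnesium bromide (1.5 equiv), THF, −78 → 0 °C
Reagents that add atoms: allylmagnesium bromide, C=CC[Mg]Br
Why: Allyl–allyl Grignard coupling, in which the symmetrical nucleophile should attack the unhindered CH2Br terminus (SN2) while the alkenyl bromide stays inert in the absence of a catalyst.

**Step 8**
Reactants: 10 (1E,5E,9E)-1-bromo-2,6,10-trimethyltetradeca-1,5,9,13-tetraene
Product: 11 2,2'-[(2S,5E,9E,13E)-14-bromo-5,9,13-trimethyltetradeca-5,9,13-triene-1,2-diyl]bis(4,4,5,5-tetramethyl-1,3,2-dioxaborolane)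
Conditions: Pt(dba)3 (3 mol%), (S,S)-TADDOL-derived phenylphosphonite (Ar = 3,5-iPr2C6H3, 3.6 mol%), B2pin2 (1.05 equiv), THF, 60 °C
Reagents that add atoms: bis(pinacolato)diboron, CC1(C)OB(OC1(C)C)B1OC(C)(C)C(C)(C)O1
Why: Platinum-catalysed enantioselective alkene diboration (B–B oxidative addition to zerovalent platinum, insertion of the only monosubstituted alkene, reductive elimination), in which the chiral phosphonite should set the secondary C–B stereocenter that becomes ring C1 while the trisubstituted alkenes do not insert.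

**Step 9**
Reactants: 11 the (2S)-1,2-bis(boronate)
Product: 12 4,4,5,5-tetramethyl-2-[(1R,3E,7E,11E)-4,8,12-trimethylcyclotetradeca-3,7,11-trien-1-yl]-1,3,2-dioxaborolane
Conditions: Pd(OAc)2 (10 mol%), RuPhos (12 mol%), KOH (3 equiv), THF/H2O 10:1, 70 °C, slow addition of 11 (final 2 mM)
Reagents that add atoms: none
Why: Intramolecular Suzuki–Miyaura coupling of a vicinal bis(boronate), in which only the primary boronate (activated by its hydroxide-bridged neighbour) should transmetallate and the alkenyl bromide couple with retention, so that the 14-membered ring closes with an (E)-C3=C4 alkene and the secondary C–B stereocenter is kept.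

**Step 10**
Reactants: 12 the macrocyclic pinacol boronic ester
Product: 14 5,5-dimethyl-2-[(1R,3E,7E,11E)-4,8,12-trimethylcyclotetradeca-3,7,11-trien-1-yl]-1,3,2-dioxaborinane, via boronic acid 13 (not isolated)
Conditions: NaIO4, NH4OAc, acetone/H2O, rt; neopentyl glycol, MgSO4, CH2Cl2, rt
Reagents that add atoms: 2,2-dimethylpropane-1,3-diol (neopentyl glycol), OCC(C)(C)CO
Why: Boronic ester exchange by periodate cleavage of the pinacol unit and condensation with neopentyl glycol, which leaves the C–B stereocenter untouched and gives the less hindered ester class that accepts hindered carbenoids.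

**Step 11**
Reactants: 3 the (2S)-TIB ester (1.5 equiv); 14 the macrocyclic neopentyl glycol boronic ester (1.0 equiv)
Product: 18 colleterpenol, (2S,5E)-6,10-dimethyl-2-[(1R,3E,7E,11E)-4,8,12-trimethylcyclotetradeca-3,7,11-trien-1-yl]undeca-5,9-dien-2-ol, via lithiated benzoate 15 (not isolated), via boronate complex 16 (not isolated), via tertiary boronic ester 17 (not isolated)
Conditions: 3, sBuLi (1.4 equiv), TMEDA (6 equiv), CPME, −60 °C, 2 h; 14, −60 °C, 2 h, then rt → 50 °C; 2 M NaOH, 30% H2O2, THF, 0 °C → rt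
Reagents that add atoms: hydrogen peroxide, OO
Why: Proposed new method: sBuLi/TMEDA should remove the carbinol proton of 3 with retention (directed by the TIB carbonyl), the tertiary carbenoid 15 should add to boron of 14 with retention to give ate complex 16, and on warming ring carbon C1 should migrate from boron to C15 antiperiplanar to the departing benzoate (inversion at C15, retention at C1) before stereoretentive oxidation of the C–B bond. The closest known reaction type is the lithiation–borylation of secondary dialkyl TIB esters with neopentyl glycol boronic esters, established for primary-alkyl, alkenyl and aryl boron partners; the extension is a secondary, macrocyclic alkyl boronic ester, argued to be feasible because the non-stabilised carbenoid is a strong nucleophile, the dioxaborinane is the least hindered ester, and secondary alkyl groups migrate readily in the related benzylic series. No ring is closed. The carbinol stereocenter is controlled only by the configuration of 3 and the ring stereocenter only by that of 14, so no CH3 versus CH2R face discrimination is needed when the bond forms. The step needs carbon migration to win over reversal of 16 to 15 and over migration of a diol oxygen; the good TIB leaving group, the small diol and keeping sBuLi below the amount of 3 (no free alkyllithium to consume 14) should secure this, and the five trisubstituted alkenes are inert to the carbenoid and to alkaline peroxide.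

**Compound list**
1 | (5E)-6,10-dimethylundeca-5,9-dien-2-one (geranylacetone) | CC(=O)CC/C=C(\C)CCC=C(C)C | starting material
2 | (2R,5E)-6,10-dimethylundeca-5,9-dien-2-ol | C[C@@H](O)CC/C=C(\C)CCC=C(C)C | intermediate
3 | (2S,5E)-6,10-dimethylundeca-5,9-dien-2-yl 2,4,6-tri(propan-2-yl)benzoate | C[C@H](OC(=O)c1c(C(C)C)cc(C(C)C)cc1C(C)C)CC/C=C(\C)CCC=C(C)C | intermediate
4 | diethyl (5E)-6,10-dimethylundeca-1,5,9-trien-2-yl phosphate | C=C(CC/C=C(\C)CCC=C(C)C)OP(=O)(OCC)OCC | intermediate
5 | (5E)-6,10-dimethylundeca-5,9-dien-1-yne | C#CCC/C=C(\C)CCC=C(C)C | intermediate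
6 | dimethyl[(1E,5E)-2,6,10-trimethylundeca-1,5,9-trien-1-yl]alane | C[Al](C)/C=C(\C)CC/C=C(\C)CCC=C(C)C | intermediate
7 | (1E,5E)-1-bromo-2,6,10-trimethylundeca-1,5,9-triene | Br/C=C(\C)CC/C=C(\C)CCC=C(C)C | intermediate
8 | (2E,6E,10E)-11-bromo-2,6,10-trimethylundeca-2,6,10-trien-1-ol | OC/C(C)=C/CC/C(C)=C/CC/C(C)=C/Br | intermediate
9 | (1E,5E,9E)-1,11-dibromo-2,6,10-trimethylundeca-1,5,9-triene | BrC/C(C)=C/CC/C(C)=C/CC/C(C)=C/Br | intermediate
10 | (1E,5E,9E)-1-bromo-2,6,10-trimethyltetradeca-1,5,9,13-tetraene | C=CCC/C(C)=C/CC/C(C)=C/CC/C(C)=C/Br | intermediate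
11 | 2,2'-[(2S,5E,9E,13E)-14-bromo-5,9,13-trimethyltetradeca-5,9,13-triene-1,2-diyl]bis(4,4,5,5-tetramethyl-1,3,2-dioxaborolane) | CC1(C)OB(OC1(C)C)[C@H](CC/C(C)=C/CC/C(C)=C/CC/C(C)=C/Br)CB1OC(C)(C)C(C)(C)O1 | intermediate
12 | 4,4,5,5-tetramethyl-2-[(1R,3E,7E,11E)-4,8,12-trimethylcyclotetradeca-3,7,11-trien-1-yl]-1,3,2-dioxaborolane | CC1(C)OB(OC1(C)C)[C@H]2C/C=C(\C)CC/C=C(\C)CC/C=C(\C)CC2 | intermediate
13 | [(1R,3E,7E,11E)-4,8,12-trimethylcyclotetradeca-3,7,11-trien-1-yl]boronic acid | OB(O)[C@H]1C/C=C(\C)CC/C=C(\C)CC/C=C(\C)CC1 | intermediate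
14 | 5,5-dimethyl-2-[(1R,3E,7E,11E)-4,8,12-trimethylcyclotetradeca-3,7,11-trien-1-yl]-1,3,2-dioxaborinane | CC1(C)COB(OC1)[C@H]2C/C=C(\C)CC/C=C(\C)CC/C=C(\C)CC2 | intermediate
15 | [(2S,5E)-6,10-dimethyl-2-{[2,4,6-tri(propan-2-yl)benzoyl]oxy}undeca-5,9-dien-2-yl]lithium | C[C@]([Li])(OC(=O)c1c(C(C)C)cc(C(C)C)cc1C(C)C)CC/C=C(\C)CCC=C(C)C | intermediate
16 | lithium boronate complex of 15 with 14 (boron bearing C15, ring C1 and the neopentyl glycol unit) | C[C@](OC(=O)c1c(C(C)C)cc(C(C)C)cc1C(C)C)(CC/C=C(\C)CCC=C(C)C)[B-]2(OCC(C)(C)CO2)[C@H]3C/C=C(\C)CC/C=C(\C)CC/C=C(\C)CC3.[Li+] | intermediate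
17 | 5,5-dimethyl-2-{(2R,5E)-6,10-dimethyl-2-[(1R,3E,7E,11E)-4,8,12-trimethylcyclotetradeca-3,7,11-trien-1-yl]undeca-5,9-dien-2-yl}-1,3,2-dioxaborinane | CC(C)=CCC/C(C)=C/CC[C@](C)(B2OCC(C)(C)CO2)[C@H]1C/C=C(\C)CC/C=C(\C)CC/C=C(\C)CC1 | intermediate
18 | colleterpenol, (2S,5E)-6,10-dimethyl-2-[(1R,3E,7E,11E)-4,8,12-trimethylcyclotetradeca-3,7,11-trien-1-yl]undeca-5,9-dien-2-ol | CC(C)=CCC/C(C)=C/CC[C@](C)(O)[C@H]1C/C=C(\C)CC/C=C(\C)CC/C=C(\C)CC1 | target

**Step count and risks**
Total: 11 steps. Longest linear sequence: 9 steps (steps 3 to 11 from geranylacetone).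

Step 11 (the labelled step). The ate complex between the hindered tertiary carbenoid and the secondary boronic ester may form slowly or revert, so that the carbenoid decomposes before the 1,2-shift, or a diol oxygen may migrate in place of carbon. The fallback uses known chemistry (Matteson substrate-controlled homologation), sets out from 12 and comes back at 18. Compound 12 is cleaved to 13 as in step 10 and condensed with (1R,2R)-1,2-dicyclohexylethane-1,2-diol to give the chiral boronic ester F1. (1,1-Dichloroethyl)lithium (CH3CHCl2, LDA, THF, −100 °C) is inserted under ZnCl2 promotion to give the α-chloro boronic ester F2; the (R,R)-diol is the enantiomer expected, by analogy with dichloromethyllithium insertions, to direct formation of the (R)-chloride. The Grignard reagent F3, made from (E)-homogeranyl bromide and magnesium, then displaces chloride with inversion through the borate to give the tertiary boronic ester F4, and NaOH/H2O2 gives 18. The carbinol carbon is then built in two operations and the side chain enters as a C11 unit instead of the intact C13 half.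

Step 9. Ring closure may lose to intermolecular coupling (oligomers), or to protodeboronation and β-hydride elimination of the alkylpalladium intermediate. The fallback sets out from 9 and comes back at 18; it moves the ring closure to the classical 9-BBN B-alkyl Suzuki manifold at the price of catalyst control at ring C1. Compound 9 is alkylated with 3-(trimethylsilyl)prop-2-ynyllithium to give the silyl enyne F5, and K2CO3/MeOH gives the terminal enyne F6. Markovnikov-selective copper-catalysed protoboration (CuCl, SIMes·HCl, NaOtBu, B2pin2, MeOH) gives the 1,1-disubstituted alkenylboronate F7. 9-BBN adds to its CH2 terminus to give the B-alkyl-9-BBN adduct F8, which is cyclised without isolation [Pd(dppf)Cl2, AsPh3, Cs2CO3, DMF/THF/H2O, slow addition] to the racemic macrocyclic pinacol boronic ester F9. Step 10 then gives the racemic neopentyl glycol ester F10, and step 11 with 3 gives 18 together with its ring epimer F11, which would have to be removed by chromatography.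

Step 5. The ene reaction may also occur at the internal trisubstituted alkene, or over-oxidation may set in, so that the (E)-allylic alcohol is formed unselectively. The fallback sets out from 7 and comes back at 8; it replaces C–H oxidation by cleavage and olefination. Terminal-selective bromohydrin formation (NBS, THF/H2O, 0 °C) gives the bromohydrin F12, K2CO3/MeOH closes it to the epoxide F13, and H5IO6 cleaves this to the aldehyde F14. Wittig reaction with Ph3P=C(CH3)CO2Et gives the (E)-enoate F15, and iBu2AlH (CH2Cl2, −78 °C) reduces it to 8.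

**Further compounds**
F1 | step 11 | (4R,5R)-4,5-dicyclohexyl-2-[(1R,3E,7E,11E)-4,8,12-trimethylcyclotetradeca-3,7,11-trien-1-yl]-1,3,2-dioxaborolane | O1[C@H](C2CCCCC2)[C@@H](C2CCCCC2)OB1[C@H]3C/C=C(\C)CC/C=C(\C)CC/C=C(\C)CC3
F2 | step 11 | (4R,5R)-2-{(1R)-1-chloro-1-[(1R,3E,7E,11E)-4,8,12-trimethylcyclotetradeca-3,7,11-trien-1-yl]ethyl}-4,5-dicyclohexyl-1,3,2-dioxaborolane | C[C@](Cl)(B1O[C@H](C2CCCCC2)[C@@H](C2CCCCC2)O1)[C@H]3C/C=C(\C)CC/C=C(\C)CC/C=C(\C)CC3
F3 | step 11 | bromo[(3E)-4,8-dimethylnona-3,7-dien-1-yl]magnesium (homogeranylmagnesium bromide) | CC(C)=CCC/C(C)=C/CC[Mg]Br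
F4 | step 11 | (4R,5R)-4,5-dicyclohexyl-2-{(2R,5E)-6,10-dimethyl-2-[(1R,3E,7E,11E)-4,8,12-trimethylcyclotetradeca-3,7,11-trien-1-yl]undeca-5,9-dien-2-yl}-1,3,2-dioxaborolane | CC(C)=CCC/C(C)=C/CC[C@](C)(B1O[C@H](C2CCCCC2)[C@@H](C2CCCCC2)O1)[C@H]3C/C=C(\C)CC/C=C(\C)CC/C=C(\C)CC3
F5 | step 9 | [(5E,9E,13E)-14-bromo-5,9,13-trimethyltetradeca-5,9,13-trien-1-yn-1-yl]trimethylsilane | C[Si](C)(C)C#CCC/C(C)=C/CC/C(C)=C/CC/C(C)=C/Br
F6 | step 9 | (5E,9E,13E)-14-bromo-5,9,13-trimethyltetradeca-5,9,13-trien-1-yne | C#CCC/C(C)=C/CC/C(C)=C/CC/C(C)=C/Br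
F7 | step 9 | 2-[(5E,9E,13E)-14-bromo-5,9,13-trimethyltetradeca-1,5,9,13-tetraen-2-yl]-4,4,5,5-tetramethyl-1,3,2-dioxaborolane | C=C(B1OC(C)(C)C(C)(C)O1)CC/C(C)=C/CC/C(C)=C/CC/C(C)=C/Br
F8 | step 9 | 9-[(5E,9E,13E)-14-bromo-5,9,13-trimethyl-2-(4,4,5,5-tetramethyl-1,3,2-dioxaborolan-2-yl)tetradeca-5,9,13-trien-1-yl]-9-borabicyclo[3.3.1]nonane | C(B1C2CCCC1CCC2)C(B3OC(C)(C)C(C)(C)O3)CC/C(C)=C/CC/C(C)=C/CC/C(C)=C/Br
F9 | step 9 | rac-4,4,5,5-tetramethyl-2-[(3E,7E,11E)-4,8,12-trimethylcyclotetradeca-3,7,11-trien-1-yl]-1,3,2-dioxaborolane | CC1(C)OB(OC1(C)C)C2C/C=C(\C)CC/C=C(\C)CC/C=C(\C)CC2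
F10 | step 9 | rac-5,5-dimethyl-2-[(3E,7E,11E)-4,8,12-trimethylcyclotetradeca-3,7,11-trien-1-yl]-1,3,2-dioxaborinane | CC1(C)COB(OC1)C2C/C=C(\C)CC/C=C(\C)CC/C=C(\C)CC2
F11 | step 9 | (2S,5E)-6,10-dimethyl-2-[(1S,3E,7E,11E)-4,8,12-trimethylcyclotetradeca-3,7,11-trien-1-yl]undeca-5,9-dien-2-ol | CC(C)=CCC/C(C)=C/CC[C@](C)(O)[C@@H]1C/C=C(\C)CC/C=C(\C)CC/C=C(\C)CC1
F12 | step 5 | (6E,10E)-3,11-dibromo-2,6,10-trimethylundeca-6,10-dien-2-ol | CC(C)(O)C(Br)CC/C(C)=C/CC/C(C)=C/Br
F13 | step 5 | 3-[(3E,7E)-8-bromo-3,7-dimethylocta-3,7-dien-1-yl]-2,2-dimethyloxirane | CC1(C)OC1CC/C(C)=C/CC/C(C)=C/Br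
F14 | step 5 | (4E,8E)-9-bromo-4,8-dimethylnona-4,8-dienal | O=CCC/C(C)=C/CC/C(C)=C/Br
F15 | step 5 | ethyl (2E,6E,10E)-11-bromo-2,6,10-trimethylundeca-2,6,10-trienoate | CCOC(=O)/C(C)=C/CC/C(C)=C/CC/C(C)=C/Br
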